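Readings and results are simulated on assumed constants; scatter was added.

At 0.333 min and at 8.00 min the south-west run is read, and the peak of intermediate A is solved at each end and the two ends are joined.

- south-west: substrate 1 M; the very flask that is asked about, followed so far
- flask: substrate 1.0 M; time 40 min

- south-west (time / min: intermediate A / %, product / %): 0.333: 26.3, 0.4; 0.667: 40.8, 2.7; 1.33: 51.1, 9.7; 2.50: 44.5, 30.0; 4.00: 29.6, 52.9; 8.00: 7.6, 80.7

(each reading ± 0.5 percentage points)

- a species is counted by the substrate in it: one homo dimer counts as two
- steps that have been proposed: intermediate A -> intermediate B; 2 substrate -> homo dimer; substrate -> intermediate A; intermediate B -> product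

- the best time, 40 min at the latest, for intermediate A
- the amount of intermediate A, in percent of the substrate charged, at that time

The flask asked about is the south-west run itself. In its last row, c(intermediate A) and c(product) add up to 88.3%. This sum is taken as an estimate of the line share, the selectivity for the way to product, with whatever substrate and intermediate B stand at that time left uncounted. In the row before it, intermediate A stands at 29.6%, and the fall to 7.6% gives a loss constant k_out of 0.340 min⁻¹. The first row, held against the line share, gives an entry constant k_in of 1.06 min⁻¹, which is faster than k_out.

For two first-order steps in a row, starting with none of the middle species, the peak comes at ln(k_in/k_out)/(k_in−k_out); taken so, the south-west flask has it at 1.58 min, later than the row at 1.33 min and far earlier than the limit of 40 min. The peak fraction, the part of the line share standing as intermediate A at that peak, is k_out/k_in raised to the power k_out/(k_in−k_out): 0.585. Multiplied by the line share, it gives 51.6%.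

The forecast reads: “The curve is flat near its top”, and it gives 1.5 min and 51.5%, a time earlier than this reckoning's.

The flask gives 1.49 min and 51.1%.

    intermediate A → intermediate B (k = 0.00610 s⁻¹)
    2 substrate → homo dimer (k = 0.00210 M⁻¹ s⁻¹)
    substrate → intermediate A (k = 0.0170 s⁻¹)
    intermediate B → product (k = 0.0340 s⁻¹)

At 40.0 min this flask holds 89.4% product, and the peak fraction 0.585 times that is 52.3%. The neighbouring flask, charged with 2.5 M of substrate, ends with 22.1% homo dimer, twice the amount in this flask, and with 77.9% product. The same peak fraction on that product gives 45.6% for the neighbouring flask, whose simulated peak of intermediate A is 45.2%.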